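**Assumptions (one line):** germacrane numbering is used for the ten-membered ring (C1–C10; C11–C13 are the lactone carbons); compounds 1, 3 and 11 are taken as catalogue chemicals; the amide enantiomer that removes the required proton in Step 3 is chosen by trial.

## Retrosynthetic overview

1. Target ⇒ desilylation, C9 acylation, outer-face syn-dihydroxylation of an (E)-9(10)-ene and oxidative 8,12-lactonisation of a 6-O-isobutyryl-5-oxocyclodec-9-ene.
2. Ten-membered ring ⇒ anionic oxy-Cope ring expansion of a trans-1,2-dialkenylcyclohexanol (breaks C5–C10, makes C7–C8), with the enolate trapped as C6–O-isobutyryl; a chair transition state relays one quaternary centre into C6–C10.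
3. Carbinol ⇒ hindered cyclohexanone + (E)-dienyl-lithium; the C2 carbinol comes from L-Selectride reduction.
4. Cyclohexanone ⇒ meso cis-2,6-dimethylcyclohexane-1,4-dione by a one-flask desymmetrising enolisation/α-alkenylation with an (E)-iodo enol ether (key step).
5. meso-Dione ⇒ Birch reduction of 2,6-dimethylhydroquinone dimethyl ether. Ring order: cyclohexane (from the arene) → cyclodecene (ring expansion) → γ-lactone.

## Route

Step 1
Reactants: 1, 2,5-dimethoxy-1,3-dimethylbenzene
Product: 2, (2R,6S)-2,6-dimethylcyclohexane-1,4-dione (cis, meso)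
Conditions: Li, NH3(l), THF, t-BuOH, −78 → −33 °C; then 2 M HCl, THF, rt
Reagents that add atoms: water, O (both carbonyl oxygens)
Why: Birch reduction of the symmetric hydroquinone diether gives the 1,4-dimethoxycyclohexa-1,4-diene, whose two enol ethers hydrolyse to the dione; acid equilibrates the two α-methyl centres to the diequatorial cis (meso) isomer.

Step 2
Reactants: 3, (E)-1,2-diiodoethene (3 equiv); 4, 4-methoxybenzyl alcohol
Product: 5, (E)-1-iodo-2-[(4-methoxybenzyl)oxy]ethene
Conditions: CuI (10 mol %), 3,4,7,8-Me4-phenanthroline, Cs2CO3, toluene, 80 °C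
Reagents that add atoms: none
Why: Ullmann-type Cu-catalysed vinylic C–O coupling with retention of alkene geometry; excess diiodide and the electron-rich product suppress double coupling.

Step 3 (key step)
Reactants: 2, (2R,6S)-2,6-dimethylcyclohexane-1,4-dione; 5, (E)-1-iodo-2-[(4-methoxybenzyl)oxy]ethene
Product: 6, (2R,6S)-2-{(E)-2-[(4-methoxybenzyl)oxy]ethenyl}-2,6-dimethylcyclohexane-1,4-dione (methyls cis)
Conditions: C₂-symmetric (PhCHMe)2NLi (the antipode that furnishes 2R,6S in 6), LiCl, THF, −78 °C; TMSCl (1.0 equiv); LDA, −78 °C; ZnCl2, −78 → 0 °C; 5, Pd2(dba)3/P(t-Bu)3 (cat.), 0 °C → rt; TBAF/AcOH, 0 °C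
Reagents that add atoms: none
Why: Proposed new method: the chiral lithium amide removes one of the enantiotopic axial α-CH2 protons of the unhindered carbonyl (Simpkins–Koga desymmetrisation, the reaction type used on cis-3,5-dimethylcyclohexanone) and TMSCl fixes this as a non-isolated 4-silyloxy-3-enone; LDA then removes the only doubly activated proton (α to C1=O and allylic, at C2), and the zinc dienolate undergoes Negishi-type Pd α-alkenylation (closest known: Pd-catalysed α-arylation/vinylation of ketone enolates to quaternary centres) at its α-carbon, anti to the C6 methyl, with retention of the E geometry (an E-β-alkoxyvinyl–Pd cannot syn-β-eliminate alkoxide), setting the 2R quaternary centre; fluoride returns the C4 ketone.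

Step 4
Reactants: 6
Product: 7, (2R,4S,6S)-4-hydroxy-2-{(E)-2-[(4-methoxybenzyl)oxy]ethenyl}-2,6-dimethylcyclohexan-1-one (OH cis to the alkenyl group, trans to both methyls)
Conditions: L-Selectride, THF, −78 °C; aq. NaBO3
Reagents that add atoms: none
Why: Substrate-controlled hydride reduction: only the unhindered C4 ketone reacts (C1 is flanked by a quaternary and a tertiary carbon), by equatorial attack opposite the axial 2-alkenyl group, giving the axial 4S alcohol.

Step 5
Reactants: 7
Product: 8, (2R,4S,6S)-4-[(tert-butyldimethylsilyl)oxy]-2-{(E)-2-[(4-methoxybenzyl)oxy]ethenyl}-2,6-dimethylcyclohexan-1-one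
Conditions: TBSOTf, 2,6-lutidine, CH2Cl2, −78 °C
Reagents that add atoms: TBSOTf, CC(C)(C)[Si](C)(C)OS(=O)(=O)C(F)(F)F
Why: Silylation of the hindered axial alcohol under buffered conditions that enol ethers tolerate; no stereocentre is affected.

Step 6
Reactants: 4, 4-methoxybenzyl alcohol; 9, 2,3-dibromoprop-1-ene
Product: 10, 1-{[(2-bromoprop-2-en-1-yl)oxy]methyl}-4-methoxybenzene
Conditions: NaH, THF/DMF, 0 °C → rt
Reagents that add atoms: none
Why: Williamson etherification at the allylic bromide; the vinylic bromide is inert to SN2.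

Step 7
Reactants: 10; 11, (E)-1,2-bis(tributylstannyl)ethene (2.5 equiv)
Product: 12, tributyl[(1E)-3-{[(4-methoxybenzyl)oxy]methyl}buta-1,3-dien-1-yl]stannane
Conditions: Pd(PPh3)4 (5 mol %), toluene, 90 °C
Reagents that add atoms: none
Why: Stille mono-coupling of the vinyl bromide with excess bis-stannane, with retention of the E geometry.

Step 8
Reactants: 8; 12
Product: 13, (1S,2R,4S,6S)-4-[(tert-butyldimethylsilyl)oxy]-2-{(E)-2-[(4-methoxybenzyl)oxy]ethenyl}-1-[(1E)-3-{[(4-methoxybenzyl)oxy]methyl}buta-1,3-dien-1-yl]-2,6-dimethylcyclohexan-1-ol (the two alkenyl groups trans)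
Conditions: 12, n-BuLi, THF, −78 °C; CeCl3; then 8, −78 °C
Reagents that add atoms: none
Why: Sn–Li exchange then organocerium 1,2-addition to the hindered, enolisable ketone; the reagent adds axially to the chair with equatorial methyls, opposite the axial C2 alkenyl group, giving the trans-dialkenyl carbinol (1S).

Step 9
Reactants: 13
Product: 14, (2S,4S,6S,7R,8S,9E)-2-[(tert-butyldimethylsilyl)oxy]-8-[(4-methoxybenzyl)oxy]-7-{3-[(4-methoxybenzyl)oxy]prop-1-en-2-yl}-4,10-dimethyl-5-oxocyclodec-9-en-6-yl 2-methylpropanoate (germacrane numbering; 2α-OTBS, 4β-Me, 6α-O-acyl, 7β-side chain, 8α-OPMB)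
Conditions: KH, 18-crown-6, THF, 0 °C → rt; −78 °C, 2-(phenylsulfonyl)-3-phenyloxaziridine; then (i-PrCO)2O, −78 → 0 °C
Reagents that add atoms: Davis oxaziridine, O1N(S(=O)(=O)c2ccccc2)C1c1ccccc1 (O at C6); isobutyric anhydride, CC(C)C(=O)OC(=O)C(C)C
Why: Anionic oxy-Cope ring expansion through a chair transition state with both E-alkenyl groups equatorial transfers the C1/C2 chirality of 13 to C7 (R) and C8 (S), gives the (E)-9-ene and the C5=C6 potassium enolate regiospecifically; Davis hydroxylation on the enolate's outer face (away from the transannular alkene) sets 6S, and in-situ acylation installs the C6 isobutyrate and differentiates O6 from O8 for the lactonisation.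

Step 10
Reactants: 14
Product: 15, (2S,4S,6S,7R,8S,9E)-2-[(tert-butyldimethylsilyl)oxy]-8-hydroxy-7-(3-hydroxyprop-1-en-2-yl)-4,10-dimethyl-5-oxocyclodec-9-en-6-yl 2-methylpropanoate
Conditions: DDQ, CH2Cl2/pH 7 buffer, 0 °C
Reagents that add atoms: none
Why: Oxidative cleavage of both PMB ethers; the silyl ether, ester, ketone and alkenes are untouched.

Step 11
Reactants: 15
Product: 16, (2S,4S,6S,7R,8S,9E)-2-[(tert-butyldimethylsilyl)oxy]-6-(isobutyryloxy)-5-oxogermacra-9,11(13)-dien-12,8-olide (trans-fused α-methylene-γ-lactone)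
Conditions: TEMPO (cat.), PhI(OAc)2, CH2Cl2, rt
Reagents that add atoms: none
Why: TEMPO/BAIB oxidative lactonisation: the primary allylic alcohol is oxidised selectively to the enal, which closes onto the only free secondary hydroxyl (8-OH) and is oxidised on to the lactone; no stereocentre changes.

Step 12
Reactants: 16
Product: 17, (2S,4S,6S,7R,8R,9S,10S)-2-[(tert-butyldimethylsilyl)oxy]-9,10-dihydroxy-6-(isobutyryloxy)-5-oxogermacr-11(13)-en-12,8-olide
Conditions: OsO4 (cat.), NMO, acetone/H2O, 0 °C → rt
Reagents that add atoms: OsO4, O=[Os](=O)(=O)=O; NMO, C[N+]1([O-])CCOCC1; water, O (the two hydroxyl oxygens)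
Why: Upjohn dihydroxylation of the electron-rich trisubstituted alkene in preference to the acrylate-type methylene; syn addition to the exposed outer face of the E-alkene (anti to the C7–C8 bond) sets 9S and 10S.

Step 13
Reactants: 17
Product: 18, 2-O-(tert-butyldimethylsilyl) derivative of the target
Conditions: (i-PrCO)2O, DMAP (cat.), pyridine, CH2Cl2, 0 °C → rt
Reagents that add atoms: isobutyric anhydride, CC(C)C(=O)OC(=O)C(C)C
Why: DMAP-catalysed acylation of the secondary 9-OH; the tertiary 10-OH does not react, and the weak base limits epimerisation at C4/C6.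

Step 14
Reactants: 18
Product: 19, target
Conditions: HF·pyridine, pyridine/THF, 0 °C → rt
Reagents that add atoms: none
Why: Fluoride-mediated desilylation of the secondary TBS ether under mildly acidic conditions that spare the esters, the α-methylene lactone and the base-sensitive α-acyloxy ketone.

## Compound list

1 | 2,5-dimethoxy-1,3-dimethylbenzene | COc1cc(C)c(OC)c(C)c1 | starting material
2 | (2R,6S)-2,6-dimethylcyclohexane-1,4-dione (cis, meso) | O=C1[C@H](C)CC(=O)C[C@@H]1C | intermediate
3 | (E)-1,2-diiodoethene | I/C=C/I | starting material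
4 | 4-methoxybenzyl alcohol | COc1ccc(CO)cc1 | starting material
5 | (E)-1-iodo-2-[(4-methoxybenzyl)oxy]ethene | COc1ccc(CO/C=C/I)cc1 | intermediate
6 | (2R,6S)-2-{(E)-2-[(4-methoxybenzyl)oxy]ethenyl}-2,6-dimethylcyclohexane-1,4-dione | O=C1[C@@](C)(/C=C/OCc2ccc(OC)cc2)CC(=O)C[C@@H]1C | intermediate
7 | (2R,4S,6S)-4-hydroxy-2-{(E)-2-[(4-methoxybenzyl)oxy]ethenyl}-2,6-dimethylcyclohexan-1-one | O=C1[C@@](C)(/C=C/OCc2ccc(OC)cc2)C[C@@H](O)C[C@@H]1C | intermediate
8 | (2R,4S,6S)-4-(TBS-oxy)-2-{(E)-2-[(4-methoxybenzyl)oxy]ethenyl}-2,6-dimethylcyclohexan-1-one | O=C1[C@@](C)(/C=C/OCc2ccc(OC)cc2)C[C@@H](O[Si](C)(C)C(C)(C)C)C[C@@H]1C | intermediate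
9 | 2,3-dibromoprop-1-ene | C=C(Br)CBr | starting material
10 | 1-{[(2-bromoprop-2-en-1-yl)oxy]methyl}-4-methoxybenzene | C=C(Br)COCc1ccc(OC)cc1 | intermediate
11 | (E)-1,2-bis(tributylstannyl)ethene | CCCC[Sn](CCCC)(CCCC)/C=C/[Sn](CCCC)(CCCC)CCCC | starting material
12 | tributyl[(1E)-3-{[(4-methoxybenzyl)oxy]methyl}buta-1,3-dien-1-yl]stannane | C=C(COCc1ccc(OC)cc1)/C=C/[Sn](CCCC)(CCCC)CCCC | intermediate
13 | (1S,2R,4S,6S)-trans-1,2-dialkenyl carbinol (see Step 8) | O[C@@]1(/C=C/C(=C)COCc2ccc(OC)cc2)[C@@](C)(/C=C/OCc2ccc(OC)cc2)C[C@@H](O[Si](C)(C)C(C)(C)C)C[C@@H]1C | intermediate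
14 | (2S,4S,6S,7R,8S,9E)-2-OTBS-8-OPMB-7-[3-(PMB-oxy)prop-1-en-2-yl]-4,10-dimethyl-5-oxocyclodec-9-en-6-yl isobutyrate | O=C1[C@@H](C)C[C@H](O[Si](C)(C)C(C)(C)C)C/C(C)=C/[C@H](OCc2ccc(OC)cc2)[C@@H](C(=C)COCc2ccc(OC)cc2)[C@@H]1OC(=O)C(C)C | intermediate
15 | (2S,4S,6S,7R,8S,9E)-2-OTBS-8-hydroxy-7-(3-hydroxyprop-1-en-2-yl)-4,10-dimethyl-5-oxocyclodec-9-en-6-yl isobutyrate | O=C1[C@@H](C)C[C@H](O[Si](C)(C)C(C)(C)C)C/C(C)=C/[C@H](O)[C@@H](C(=C)CO)[C@@H]1OC(=O)C(C)C | intermediate
16 | (2S,4S,6S,7R,8S,9E)-2-OTBS-6-(isobutyryloxy)-5-oxogermacra-9,11(13)-dien-12,8-olide | C=C1C(=O)O[C@@H]2[C@@H]1[C@H](OC(=O)C(C)C)C(=O)[C@@H](C)C[C@H](O[Si](C)(C)C(C)(C)C)C/C(C)=C/2 | intermediate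
17 | (2S,4S,6S,7R,8R,9S,10S)-2-OTBS-9,10-dihydroxy-6-(isobutyryloxy)-5-oxogermacr-11(13)-en-12,8-olide | C=C1C(=O)O[C@@H]2[C@@H]1[C@H](OC(=O)C(C)C)C(=O)[C@@H](C)C[C@H](O[Si](C)(C)C(C)(C)C)C[C@](C)(O)[C@H]2O | intermediate
18 | 2-O-TBS derivative of the target | C=C1C(=O)O[C@@H]2[C@@H]1[C@H](OC(=O)C(C)C)C(=O)[C@@H](C)C[C@H](O[Si](C)(C)C(C)(C)C)C[C@](C)(O)[C@H]2OC(=O)C(C)C | intermediate
19 | target (2S,4S,6S,7R,8R,9S,10S) | C=C1C(=O)O[C@@H]2[C@@H]1[C@H](OC(=O)C(C)C)C(=O)[C@@H](C)C[C@H](O)C[C@](C)(O)[C@H]2OC(=O)C(C)C | target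

## Step count and risks

Total steps: 14. Longest linear sequence: 11 (Steps 1, 3, 4, 5, 8, 9, 10, 11, 12, 13, 14 from compound 1).

Steps most likely to fail:

1. **Step 3** (one-flask desymmetrisation/alkenylation). Risks: ee with a second carbonyl present, C2–H versus C6–H selectivity in the second deprotonation, α versus γ coupling of the dienolate, and Pd-induced aromatisation. Fallback: make the quaternary centre by SN2 chemistry instead. Oxidise 4-methoxy-2,6-dimethylphenol (PhI(OAc)2, MeOH) to the quinone monoketal, hydrogenate to the meso ketal-ketone, desymmetrise with the chiral amide (whichever antipode leads to 8) and allylate at −78 °C, then hydrolyse the ketal, reduce with L-Selectride, silylate, ozonise, and O-alkylate the aldehyde enolate with PMBCl (E-selectivity of this last operation is not secured) to reach 8. This is longer but uses no Pd or dienolate.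

2. **Step 9** (oxy-Cope/hydroxylation/acylation cascade). Risks: the reactive chair needs both methyls axial, the enolate may equilibrate towards C4, and the face selectivity and yield of the Davis step are uncertain. Fallback: a neutral sequence. Heat the TMS ether of 13 (siloxy-Cope) to obtain the C5 silyl enol ether directly, then carry out Rubottom oxidation with DMDO at −78 °C and acylate.

3. **Step 12** (dihydroxylation). Risks: the outer-face selectivity depends on the macrocycle keeping its Cope-derived conformation, and the methylene lactone may compete. Fallback: Woodward cis-hydroxy-acyloxylation (I2, silver isobutyrate, wet i-PrCO2H). It delivers the syn-diol monoester on the face opposite to that attacked by OsO4 and installs the C9 isobutyrate directly, replacing Steps 12–13.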